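## Structural features

The target is a guaiane. A 2-methylcyclopent-2-enone (C1–C5: ketone at C3, methyl on C4, C4=C5) is fused along C1–C5 to a cycloheptane (C5, C6, C7, C8, C9, C10, C1). The seven-membered ring carries four stereocentres in two adjacent pairs. C1 (ring-fusion hydrogen) stands next to C10 (methyl), and C7 (the C11 dimethylcarbinol acetate) next to C8 (methacrylate). The pairs are separated by C9 on one side and by C6 and the sp2 carbon C5 on the other. H1, the C10 methyl, the C8 oxygen and C11 all lie on one face (1R,7S,8R,10S).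

The methacrylate is a conjugate acceptor that polymerises and does not survive hydrides or organometallics. The tertiary acetate eliminates easily. C1 is γ to the enone and is lost if the enone dienolises toward it. Both esters are therefore introduced last, and strong base is avoided once C1 is set.

The real difficulty is the control of two stereo-pairs that are remote from each other on a flexible ring, together with a tertiary carbinol beside an acylated secondary alcohol.

The key step uses the fact that C1 is the γ-carbon of the enone and C10 its neighbour, while C8 is oxygenated and C7 is at ester level. C6, C7 and C8 can then be read as a donor–acceptor cyclopropane. Its two cis alkenyl arms are the C1=C5 bond of the enone's dienol ether and a C9=C10 (Z)-propenyl group. Their [3,3] shift forms C1–C10, closes the seven-membered ring, and leaves C8 as an enol ether and C7 as the α-carbon of a future β-keto ester.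

## Logic of the disconnections

**28 to 26 (through 27).** The two acyl C–O bonds at O11 and O8 are cut. These esters are the most fragile groups, so they go on last. This leaves a robust diol. The forward steps must tell the secondary hydroxyl from the tertiary one and must acylate the tertiary one without elimination.

**26 to 22 (through 25 and 23).** The two C11–CH3 bonds are cut, so C11 becomes the ester carbon of 22. This is the oxidation level that a cyclopropane acceptor can supply. The forward step needs a strongly basic methyl nucleophile, so the C3 carbonyl is masked by reduction (23) and returned by allylic oxidation (25 to 26). C7 must not epimerise on the way.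

**22 to 21.** The C8–H bond is cut, which takes the C7/C8 pair back to a β-keto ester. The cut is made here because this is the only stage at which C7 can be inverted, and the key step delivers C7 with the wrong orientation. Two stereocentres are traded for one epimerisable pair. The forward step must be a dynamic kinetic reduction that puts hydride anti to the ester and on the correct face relative to the remote C1/C10 pair, so it needs catalyst control.

**21 to 20.** The two O–Si bonds are restored, so both carbonyls become silyl enol ethers. The forward hydrolysis must return the C4=C5 enone without dienolisation toward C1.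

**20 to 17 (key step, through 19).** C1–C10 is cut and C6–C8 is re-formed. This retro-Cope step exchanges the bicycle for a cyclopentenone bearing a cis-dialkenylcyclopropane. It is chosen because one stereospecific step closes the seven-membered ring and sets C1 and C10 in relative and absolute sense. It demands a cis relation of the two alkenyl arms, an ester trans to both, a (Z)-alkene, dienol ether formation toward C1, and a substrate that tolerates heating.

**17 to 16.** The two C–H bonds of the (Z)-alkene are removed to give an alkyne. Syn semi-hydrogenation guarantees the geometry, and no isomerisable (Z)-enone is ever handled. The small linear alkyne also steers the enol ether geometry of 12. The dialkenylcyclopropane stays masked until the last moment. The forward step must stop at the alkene and spare enone and cyclopropane.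

**16 to 14 (through 15).** The C3 ketone is taken back to a silyl-protected carbinol. With the enone in place, the C6=C8 enol ether would be a vinylogous push–pull alkene and would not react with an electrophilic carbenoid. The forward steps need silyl groups that can be told apart (secondary allylic against tertiary cyclopropyl) and a neutral oxidation.

**14 to 12 and 13.** C6–C7 and C7–C8 are cut. C7 arrives with its ester as a single carbenoid carbon, and the cyclopropane stereochemistry follows from the alkene geometry and the catalyst. The forward step must select the enol ether among three π-systems, place the ester trans to both carbon substituents, and discriminate the alkene faces.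

**12 to 10.** The enol O–Si bond is cut. The forward enolisation must put the ring trans to oxygen, because this geometry becomes the cis relation of the two arms on the cyclopropane.

**10 to 7 and 8.** The C8–C9 bond is cut as an acyl substitution by an alkynyl metal. This is convergent and brings in C9, C10 and the C10 methyl. The forward step must stop at the ketone despite the acidic C6 methylene.

**7 to 1 and 2 (through 6 and 5).** The O–Si and C3–H bonds and then C5–C6 are cut. The five-membered ring with its C4 methyl is bought ready-made, and C6/C8 are added as an acetate enolate with transposition of the enone. Building the cyclopentenone after cyclopropanation (aldehyde, acyl-anion addition to a vinyl ketone, aldol) was rejected. An acyl-anion equivalent next to a cyclopropane with a vicinal ester and silyloxy group is expected to open the ring. The forward step needs 1,2-addition to a deactivated carbonyl.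

## Other disconnections considered

**Alternative 1:** The cut is C1–C5 with C5–C10 restored, which turns the hydroazulenone into the cross-conjugated decalin dienone A1. In the forward sense, irradiation of A1 in acetic acid would bond C1 to C5 and open C5–C10 with capture of acetate at C10. This is the acid-mediated photorearrangement of 4-substituted cyclohexa-2,5-dienones to 5/7-fused ketones, and it would give A2.

- In its favour: A1 should be reachable in very few steps by asymmetric annulation and dehydrogenation. Its single quaternary centre would be relayed stereospecifically to C1. The C3 ketone, the C4 methyl and the C4=C5 bond arrive together.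
- Equal or better than the chosen plan: on step count to the bicyclic core it is better. On delivery of the enone it is equal.
- Against it: A2 carries oxygen at C10 where the target has hydrogen. The acetate is cis to H1 and the methyl trans, so replacement by hydrogen needs net inversion through elimination and a face-selective hydrogenation. A2 has no C7 substituent and only a masked ketone at C8. C7 would have to be functionalised in competition with C9, and C7, C8 and C10 would all rest on substrate control. The photoreaction needs dilution and has competing channels.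
- Comparison: the alternative sets one of the four centres, the chosen plan two, and the chosen plan also leaves handles for the other two. Both key steps are stereospecific, one photochemical through charged intermediates, the other thermal and pericyclic. The alternative is shorter to the core and is expected to be longer after it.

**Alternative 2:** The cut is C1–C2, with the C3 oxygen returned to C4 as a propargylic pivalate. This removes the cyclopentenone from the fully substituted cycloheptene A3. In the forward sense, Ph3PAuCl with AgSbF6 (monovalent gold) would trigger 1,2-acyloxy migration and C1–C2 bond formation. Hydrolysis of the dienyl ester would give A4, the target without its C4 methyl.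

- In its favour: the conditions are mild, catalytic and tolerant of both esters. The propargylic centre should pass its configuration to C1 (new bond anti to the departing oxygen, hence the (4S) configuration drawn for A3).
- Better than the chosen plan: the five-membered ring is made last, so no enone has to be masked while the carbinol is built. The chosen plan needs a reduction–oxidation bracket for this.
- Against it: A4 lacks the C4 methyl. Its introduction (α-halogenation and cross-coupling) in the presence of the methacrylate adds steps. A tertiary propargylic ester that already carried the methyl should ionise more freely and transfer chirality less faithfully. A3 itself holds the C7, C8 and C10 centres on a cycloheptene, so the hard part is only moved into the precursor. The ring centres may oppose the transfer.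
- Comparison: the alternative forms the five-membered ring and one centre, the chosen plan the seven-membered ring and two. Both mechanisms are stereospecific in principle. On step economy the two are judged about equal once the synthesis of A3 is counted.

**Alternative 3:** The cuts are C1–C5 and C8–C9, which lead back to the furan A5 with a tethered allylic acetate. In the forward sense, TiCl4 (tetravalent titanium) would ionise the acetate, and the 2-(silylmethyl)allyl cation would add across the furan α-carbons to give A6 after loss of silicon.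

- In its favour and better than the chosen plan: one step would form two rings, two C–C bonds and the centres C1, C5 and C8. The chosen plan forms one ring, one bond and two centres. The furan oxygen becomes the C8 oxygen with a fixed relation to the ring fusion, so no dynamic reduction is needed at C8. A later β-elimination of the C5–O bond from the C3 ketone would reveal the enone and the C8 hydroxyl together.
- Against it: C10 arrives as a methylene and C7 as an enoate carbon, so both need face-selective reductions under substrate control. The chosen plan sets C10 in its key step. The ester lowers the reactivity of the furan toward the cation. Acetal and acetate must both survive the Lewis acid. The C4 methyl centre of A5 has to direct the facial and compact-or-extended selectivity and is then destroyed.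
- Comparison: the alternative is stronger on complexity gained in the key step and on C8. The chosen plan is stronger on C10 and on the number of stereochemical corrections left afterwards. Overall step economy is expected to be similar.

Key step: step 10

Assumptions (remarks on the chemistry):
- The sense of induction of the three chiral reagents is assigned by analogy with their standard substrates: (S)-Me-CBS to the (R)-carbinol, CuOTf with (S,S)-t-Bu-box to the (R) configuration at the ester-bearing cyclopropane carbon, and RuCl(p-cymene)[(R,R)-TsDPEN] to hydride delivery on the Si face of C8. The antipodal reagent would take its place in the same step if a sense proved opposite.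
- Compounds 2 and 8 are taken as commercially available.

## Route

Step 1
Reactants: 1 ethyl acetate; 2 3-ethoxy-2-methylcyclopent-2-en-1-one
Product: 5 ethyl 2-(2-methyl-3-oxocyclopent-1-en-1-yl)acetate, via lithium enolate of ethyl acetate 3 (not isolated), via tertiary alcohol aldol adduct 4 (not isolated)
Conditions: LiN(i-Pr)2, THF, −78 °C; then 2, −78 to −30 °C; then 1 M HCl, rt
Reagents that add atoms: water, O
Why: Stork–Danheiser sequence: enolate 3 adds 1,2 to the vinylogous ester carbonyl, and aqueous acid hydrolyses the enol ether of 4 and dehydrates the tertiary alcohol. The enone is thereby transposed and the new C5–C6 bond sits on its β-carbon; no stereocentre is formed.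

Step 2
Reactants: 5 ethyl 2-(2-methyl-3-oxocyclopent-1-en-1-yl)acetate
Product: 6 ethyl 2-[(3R)-3-hydroxy-2-methylcyclopent-1-en-1-yl]acetate
Conditions: (S)-Me-CBS (0.1 equiv), BH3·SMe2, THF, −20 °C; MeOH quench
Reagents that add atoms: none
Why: Corey–Bakshi–Shibata 1,2-reduction with the substituted alkene as the large group should give the (R)-carbinol; the ester and the tetrasubstituted alkene are inert at this temperature. The carbinol masks the enone so that the later enol ether is not deactivated, and as a temporary stereocentre it turns any cyclopropane antipode formed in step 6 into a separable diastereomer.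

Step 3
Reactants: 6 ethyl 2-[(3R)-3-hydroxy-2-methylcyclopent-1-en-1-yl]acetate
Product: 7 ethyl 2-[(3R)-2-methyl-3-(triethylsilyloxy)cyclopent-1-en-1-yl]acetate
Conditions: Et3SiCl, imidazole, CH2Cl2, 0 °C to rt
Reagents that add atoms: chlorotriethylsilane, CC[Si](Cl)(CC)CC
Why: Standard silylation of a secondary alcohol; the triethylsilyl group is chosen because it can later be removed beside a hindered tertiary tert-butyldimethylsilyl ether.

Step 4
Reactants: 7 ethyl 2-[(3R)-2-methyl-3-(triethylsilyloxy)cyclopent-1-en-1-yl]acetate; 8 prop-1-yn-1-ylmagnesium bromide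
Product: 10 1-[(3R)-2-methyl-3-(triethylsilyloxy)cyclopent-1-en-1-yl]pent-3-yn-2-one, via Weinreb amide 9 (not isolated)
Conditions: MeNH(OMe)·HCl, i-PrMgCl, THF, −20 °C; then 8, 0 °C to rt; aq NH4Cl
Reagents that add atoms: none
Why: One-pot ester to ketone conversion through Weinreb amide 9, formed with the chloromagnesium amide; the chelated tetrahedral adduct of 8 stops at the ketone stage and keeps the acidic C6 methylene untouched until work-up. The alkyne is the latent (Z)-propenyl group.

Step 5
Reactants: 10 1-[(3R)-2-methyl-3-(triethylsilyloxy)cyclopent-1-en-1-yl]pent-3-yn-2-one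
Product: 12 tert-butyl(dimethyl){[(1E)-1-[(3R)-2-methyl-3-(triethylsilyloxy)cyclopent-1-en-1-yl]pent-1-en-3-yn-2-yl]oxy}silane, via lithium dienolate 11 (not isolated)
Conditions: LiN(i-Pr)2, THF, −78 °C (10 added to the base); then TBSOTf, −78 to 0 °C
Reagents that add atoms: tert-butyldimethylsilyl trifluoromethanesulfonate, CC(C)(C)[Si](C)(C)OS(=O)(=O)C(F)(F)F
Why: Kinetic enolisation through a closed (Ireland-type) transition state: with only a slim alkynyl group on the carbonyl, the bulky ring on C6 avoids the isopropyl groups of the amide and ends trans to oxygen, cis to the alkyne. O-silylation of 11 fixes this (E) geometry, which becomes the cis relation of the two arms on the cyclopropane.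

Step 6
Reactants: 12 tert-butyl(dimethyl){[(1E)-1-[(3R)-2-methyl-3-(triethylsilyloxy)cyclopent-1-en-1-yl]pent-1-en-3-yn-2-yl]oxy}silane; 13 ethyl diazoacetate
Product: 14 ethyl (1R,2S,3S)-2-[(tert-butyldimethylsilyl)oxy]-3-[(3R)-2-methyl-3-(triethylsilyloxy)cyclopent-1-en-1-yl]-2-(prop-1-yn-1-yl)cyclopropane-1-carboxylate
Conditions: (CuOTf)2·C6H6 (cat.), (S,S)-t-Bu-box (cat.), CH2Cl2, 0 °C to rt, slow addition of 13
Reagents that add atoms: none
Why: Asymmetric cyclopropanation of a silyl enol ether by the electrophilic carbenoid from 13; the trisubstituted enol ether is the most nucleophilic π-bond, ahead of the hindered tetrasubstituted ring alkene and the alkyne. Addition is stereospecific (ring and alkyne stay cis) and the carbenoid bonds first to C6 with its ester turned away from the ring, so the ester ends trans to both carbon arms. The ligand sets the ester carbon as (R), which fixes C6 and C8 as drawn.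

Step 7
Reactants: 14 ethyl (1R,2S,3S)-2-[(tert-butyldimethylsilyl)oxy]-3-[(3R)-2-methyl-3-(triethylsilyloxy)cyclopent-1-en-1-yl]-2-(prop-1-yn-1-yl)cyclopropane-1-carboxylate
Product: 15 ethyl (1R,2S,3S)-2-[(tert-butyldimethylsilyl)oxy]-3-[(3R)-3-hydroxy-2-methylcyclopent-1-en-1-yl]-2-(prop-1-yn-1-yl)cyclopropane-1-carboxylate
Conditions: HF·pyridine, pyridine, THF, 0 °C
Reagents that add atoms: none
Why: Buffered fluoride cleaves the secondary allylic triethylsilyl ether much faster than the tertiary cyclopropyl tert-butyldimethylsilyl ether; buffering and low temperature keep the donor–acceptor cyclopropane closed.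

Step 8
Reactants: 15 ethyl (1R,2S,3S)-2-[(tert-butyldimethylsilyl)oxy]-3-[(3R)-3-hydroxy-2-methylcyclopent-1-en-1-yl]-2-(prop-1-yn-1-yl)cyclopropane-1-carboxylate
Product: 16 ethyl (1R,2S,3S)-2-[(tert-butyldimethylsilyl)oxy]-3-(2-methyl-3-oxocyclopent-1-en-1-yl)-2-(prop-1-yn-1-yl)cyclopropane-1-carboxylate
Conditions: MnO2, CH2Cl2, rt
Reagents that add atoms: none
Why: Neutral allylic oxidation returns the enone and removes the temporary C3 stereocentre; the silyloxycyclopropane and alkyne are not affected.

Step 9
Reactants: 16 ethyl (1R,2S,3S)-2-[(tert-butyldimethylsilyl)oxy]-3-(2-methyl-3-oxocyclopent-1-en-1-yl)-2-(prop-1-yn-1-yl)cyclopropane-1-carboxylate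
Product: 17 ethyl (1R,2S,3S)-2-[(tert-butyldimethylsilyl)oxy]-3-(2-methyl-3-oxocyclopent-1-en-1-yl)-2-[(1Z)-prop-1-en-1-yl]cyclopropane-1-carboxylate
Conditions: H2 (1 atm), Pd/CaCO3 poisoned with Pb(OAc)2, quinoline, EtOAc, rt
Reagents that add atoms: none
Why: Syn semi-hydrogenation of the alkyne on the poisoned catalyst gives the (Z)-alkene; the tetrasubstituted enone and the cyclopropane are not reduced. Compound 17 should be stable enough to handle cold, because a Cope shift across its C4=C5 bond would put two methyl groups inward.

Step 10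
Reactants: 17 ethyl (1R,2S,3S)-2-[(tert-butyldimethylsilyl)oxy]-3-(2-methyl-3-oxocyclopent-1-en-1-yl)-2-[(1Z)-prop-1-en-1-yl]cyclopropane-1-carboxylate
Product: 20 ethyl (5R,8R,8aR)-2,6-bis[(tert-butyldimethylsilyl)oxy]-3,8-dimethyl-1,5,8,8a-tetrahydroazulene-5-carboxylate, via cross-conjugated silyloxycyclopentadiene 18 (not isolated), via linear silyloxycyclopentadiene 19 (not isolated)
Conditions: TBSOTf, Et3N (excess), toluene, 0 °C to rt; then 80 °C, dilute
Reagents that add atoms: tert-butyldimethylsilyl trifluoromethanesulfonate, CC(C)(C)[Si](C)(C)OS(=O)(=O)C(F)(F)F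
Why: TBSOTf silylates the enone oxygen and Et3N removes a ring proton to give first the cross-conjugated diene 18; suprafacial [1,5]-hydrogen shifts around the five-membered ring equilibrate it with 19, in which the C1=C5 bond and the (Z)-propenyl group are cis on the cyclopropane. Compound 19 then undergoes the [3,3]-sigmatropic (Cope) rearrangement of a cis-1,2-dialkenylcyclopropane through the boat transition state, forming C1–C10, breaking C6–C8 and moving the double bonds to C5=C6 and C8=C9. The closest known reaction type is the divinylcyclopropane to cycloheptadiene rearrangement set off by enol silylation of 2-vinylcyclopropyl ketones; here the enol ether is the vinylogous one. The seven-membered ring is closed inside the concerted suprafacial six-electron shift itself, driven by release of cyclopropane strain, so no separate cyclisation mode applies. C1 is controlled by the boat geometry, in which its ring hydrogen points inward because C2 and C4 are tied back in the five-membered ring, and C10 by the (Z)-alkene, whose methyl also points inward; H1 and the C10 methyl therefore end cis, and the absolute sense follows from the configurations of cyclopropane carbons C6 and C8. The step needs reaction through C1 and not through C4: a shift across C4=C5 in 17 or 18 would put two methyl groups inward and create a quaternary centre, and only 19 offers an inward hydrogen, so the equilibrating dienes should drain through 19. The boat must also stay open, which the C7 ester, trans to both arms, secures; the one inward methyl is the reason for heating.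

Step 11
Reactants: 20 ethyl (5R,8R,8aR)-2,6-bis[(tert-butyldimethylsilyl)oxy]-3,8-dimethyl-1,5,8,8a-tetrahydroazulene-5-carboxylate
Product: 21 ethyl (8S,8aR)-3,8-dimethyl-2,6-dioxo-1,2,4,5,6,7,8,8a-octahydroazulene-5-carboxylate (C5 epimers in equilibrium through the enol)
Conditions: 1 M HCl, THF, 0 °C to rt
Reagents that add atoms: none
Why: Acid hydrolysis of both silyl enol ethers: protonation of the dienol ether at C6 returns the conjugated C4=C5 enone and protonation at C9 gives the C8 ketone. C7 becomes the epimerisable α-carbon of a β-keto ester; mild acid and short contact avoid dienolisation toward C1.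

Step 12
Reactants: 21 ethyl (8S,8aR)-3,8-dimethyl-2,6-dioxo-1,2,4,5,6,7,8,8a-octahydroazulene-5-carboxylate
Product: 22 ethyl (5S,6R,8S,8aR)-6-hydroxy-3,8-dimethyl-2-oxo-1,2,4,5,6,7,8,8a-octahydroazulene-5-carboxylate
Conditions: RuCl(p-cymene)[(R,R)-TsDPEN] (cat.), HCO2H/Et3N (5:2), CH2Cl2, rt
Reagents that add atoms: none
Why: Noyori–Ikariya transfer hydrogenation with dynamic kinetic resolution: C7 epimerises through the enol in the buffered medium, the bulky catalyst-bound hydride approaches C8 anti to the ester (cis hydroxy ester), and the catalyst selects the Si face of C8 and with it the (7S) epimer. The hindered tetrasubstituted enone is not expected to be reduced.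

Step 13
Reactants: 22 ethyl (5S,6R,8S,8aR)-6-hydroxy-3,8-dimethyl-2-oxo-1,2,4,5,6,7,8,8a-octahydroazulene-5-carboxylate
Product: 23 ethyl (5S,6R,8S,8aR)-2,6-dihydroxy-3,8-dimethyl-1,2,4,5,6,7,8,8a-octahydroazulene-5-carboxylate (C2 epimers)
Conditions: NaBH4, CeCl3·7H2O, MeOH, −40 to 0 °C
Reagents that add atoms: none
Why: Luche 1,2-reduction masks the enone as an allylic alcohol before the organometallic step; the ester is untouched and the configuration of the new carbinol is irrelevant because it is oxidised again in step 15.

Step 14
Reactants: 23 ethyl (5S,6R,8S,8aR)-2,6-dihydroxy-3,8-dimethyl-1,2,4,5,6,7,8,8a-octahydroazulene-5-carboxylate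
Product: 25 (5S,6R,8S,8aR)-5-(2-hydroxypropan-2-yl)-3,8-dimethyl-1,2,4,5,6,7,8,8a-octahydroazulene-2,6-diol (C2 epimers), via methyl ketone 24 (not isolated)
Conditions: MeMgBr (excess), THF, −20 °C to rt; aq NH4Cl
Reagents that add atoms: methylmagnesium bromide, C[Mg]Br
Why: Double Grignard addition to the ester through ketone 24, after two equivalents are spent on the hydroxyls; no other carbonyl is present. The bromomagnesium alkoxide beside the ketone is not expected to undergo retro-aldol cleavage at this temperature, and C7 can no longer epimerise once C11 is a carbinol.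

Step 15
Reactants: 25 (5S,6R,8S,8aR)-5-(2-hydroxypropan-2-yl)-3,8-dimethyl-1,2,4,5,6,7,8,8a-octahydroazulene-2,6-diol
Product: 26 (5S,6R,8S,8aR)-6-hydroxy-5-(2-hydroxypropan-2-yl)-3,8-dimethyl-4,5,6,7,8,8a-hexahydroazulen-2(1H)-one
Conditions: MnO2, CH2Cl2, rt
Reagents that add atoms: none
Why: MnO2 oxidises only the allylic C3 carbinol and leaves the saturated secondary and the tertiary alcohols; both C3 epimers converge on the enone.

Step 16
Reactants: 26 (5S,6R,8S,8aR)-6-hydroxy-5-(2-hydroxypropan-2-yl)-3,8-dimethyl-4,5,6,7,8,8a-hexahydroazulen-2(1H)-one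
Product: 27 (5S,6R,8S,8aR)-5-(2-hydroxypropan-2-yl)-3,8-dimethyl-2-oxo-1,2,4,5,6,7,8,8a-octahydroazulen-6-yl 2-methylprop-2-enoate
Conditions: methacrylic anhydride, Et3N, DMAP (cat.), BHT (trace), CH2Cl2, 0 °C to rt
Reagents that add atoms: methacrylic anhydride, CC(=C)C(=O)OC(=O)C(C)=C
Why: Nucleophile-catalysed acylation takes the secondary C8 hydroxyl; the tertiary C11 hydroxyl does not react under these conditions, and the radical inhibitor suppresses polymerisation.

Step 17
Reactants: 27 (5S,6R,8S,8aR)-5-(2-hydroxypropan-2-yl)-3,8-dimethyl-2-oxo-1,2,4,5,6,7,8,8a-octahydroazulen-6-yl 2-methylprop-2-enoate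
Product: 28 (5S,6R,8S,8aR)-5-(2-acetoxypropan-2-yl)-3,8-dimethyl-2-oxo-1,2,4,5,6,7,8,8a-octahydroazulen-6-yl 2-methylprop-2-enoate
Conditions: Ac2O, DMAP, Et3N, CH2Cl2, rt to 40 °C
Reagents that add atoms: acetic anhydride, CC(=O)OC(C)=O
Why: Steglich-type acetylation of the tertiary alcohol under basic, non-ionising conditions that the enone and the methacrylate tolerate; migration of the methacrylate to the tertiary oxygen is not favoured.

## Compound list

1 | ethyl acetate | CCOC(C)=O | starting material
2 | 3-ethoxy-2-methylcyclopent-2-en-1-one | CCOC1=C(C)C(=O)CC1 | starting material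
3 | lithium 1-ethoxyethenolate (lithium enolate of ethyl acetate) | [Li+].[O-]C(=C)OCC | intermediate
4 | ethyl 2-(3-ethoxy-1-hydroxy-2-methylcyclopent-2-en-1-yl)acetate (racemic; present as its lithium alkoxide) | CCOC(=O)CC1(O)CCC(OCC)=C1C | intermediate
5 | ethyl 2-(2-methyl-3-oxocyclopent-1-en-1-yl)acetate | CCOC(=O)CC1=C(C)C(=O)CC1 | intermediate
6 | ethyl 2-[(3R)-3-hydroxy-2-methylcyclopent-1-en-1-yl]acetate | CCOC(=O)CC1=C(C)[C@H](O)CC1 | intermediate
7 | ethyl 2-[(3R)-2-methyl-3-(triethylsilyloxy)cyclopent-1-en-1-yl]acetate | CCOC(=O)CC1=C(C)[C@H](O[Si](CC)(CC)CC)CC1 | intermediate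
8 | prop-1-yn-1-ylmagnesium bromide | CC#C[Mg]Br | starting material
9 | N-methoxy-N-methyl-2-[(3R)-2-methyl-3-(triethylsilyloxy)cyclopent-1-en-1-yl]acetamide | CON(C)C(=O)CC1=C(C)[C@H](O[Si](CC)(CC)CC)CC1 | intermediate
10 | 1-[(3R)-2-methyl-3-(triethylsilyloxy)cyclopent-1-en-1-yl]pent-3-yn-2-one | CC#CC(=O)CC1=C(C)[C@H](O[Si](CC)(CC)CC)CC1 | intermediate
11 | lithium (1E)-1-[(3R)-2-methyl-3-(triethylsilyloxy)cyclopent-1-en-1-yl]pent-1-en-3-yn-2-olate | CC#C/C([O-])=C\C1=C(C)[C@H](O[Si](CC)(CC)CC)CC1.[Li+] | intermediate
12 | tert-butyl(dimethyl){[(1E)-1-[(3R)-2-methyl-3-(triethylsilyloxy)cyclopent-1-en-1-yl]pent-1-en-3-yn-2-yl]oxy}silane (ring cis to the alkyne) | CC#C/C(O[Si](C)(C)C(C)(C)C)=C\C1=C(C)[C@H](O[Si](CC)(CC)CC)CC1 | intermediate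
13 | ethyl diazoacetate | CCOC(=O)C=[N+]=[N-] | starting material
14 | ethyl (1R,2S,3S)-2-[(tert-butyldimethylsilyl)oxy]-3-[(3R)-2-methyl-3-(triethylsilyloxy)cyclopent-1-en-1-yl]-2-(prop-1-yn-1-yl)cyclopropane-1-carboxylate | CC1=C(CC[C@H]1O[Si](CC)(CC)CC)[C@@H]2[C@@H](C(=O)OCC)[C@]2(O[Si](C)(C)C(C)(C)C)C#CC | intermediate
15 | ethyl (1R,2S,3S)-2-[(tert-butyldimethylsilyl)oxy]-3-[(3R)-3-hydroxy-2-methylcyclopent-1-en-1-yl]-2-(prop-1-yn-1-yl)cyclopropane-1-carboxylate | CC1=C(CC[C@H]1O)[C@@H]2[C@@H](C(=O)OCC)[C@]2(O[Si](C)(C)C(C)(C)C)C#CC | intermediate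
16 | ethyl (1R,2S,3S)-2-[(tert-butyldimethylsilyl)oxy]-3-(2-methyl-3-oxocyclopent-1-en-1-yl)-2-(prop-1-yn-1-yl)cyclopropane-1-carboxylate | CC1=C(CCC1=O)[C@@H]2[C@@H](C(=O)OCC)[C@]2(O[Si](C)(C)C(C)(C)C)C#CC | intermediate
17 | ethyl (1R,2S,3S)-2-[(tert-butyldimethylsilyl)oxy]-3-(2-methyl-3-oxocyclopent-1-en-1-yl)-2-[(1Z)-prop-1-en-1-yl]cyclopropane-1-carboxylate (key-step precursor) | CC1=C(CCC1=O)[C@@H]2[C@@H](C(=O)OCC)[C@]2(O[Si](C)(C)C(C)(C)C)/C=C\C | intermediate
18 | ethyl (1R,2S,3S)-2-[(tert-butyldimethylsilyl)oxy]-3-{3-[(tert-butyldimethylsilyl)oxy]-2-methylcyclopenta-1,3-dien-1-yl}-2-[(1Z)-prop-1-en-1-yl]cyclopropane-1-carboxylate | CC1=C(CC=C1O[Si](C)(C)C(C)(C)C)[C@@H]2[C@@H](C(=O)OCC)[C@]2(O[Si](C)(C)C(C)(C)C)/C=C\C | intermediate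
19 | ethyl (1R,2S,3S)-2-[(tert-butyldimethylsilyl)oxy]-3-{4-[(tert-butyldimethylsilyl)oxy]-5-methylcyclopenta-1,4-dien-1-yl}-2-[(1Z)-prop-1-en-1-yl]cyclopropane-1-carboxylate | CC1=C(O[Si](C)(C)C(C)(C)C)CC=C1[C@@H]2[C@@H](C(=O)OCC)[C@]2(O[Si](C)(C)C(C)(C)C)/C=C\C | intermediate
20 | ethyl (5R,8R,8aR)-2,6-bis[(tert-butyldimethylsilyl)oxy]-3,8-dimethyl-1,5,8,8a-tetrahydroazulene-5-carboxylate (key-step product) | CC1=C(O[Si](C)(C)C(C)(C)C)C[C@H]2C1=C[C@@H](C(=O)OCC)C(O[Si](C)(C)C(C)(C)C)=C[C@@H]2C | intermediate
21 | ethyl (8S,8aR)-3,8-dimethyl-2,6-dioxo-1,2,4,5,6,7,8,8a-octahydroazulene-5-carboxylate (C5 epimers and enol) | O=C1C[C@H](C)[C@H]2CC(=O)C(C)=C2CC1C(=O)OCC | intermediate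
22 | ethyl (5S,6R,8S,8aR)-6-hydroxy-3,8-dimethyl-2-oxo-1,2,4,5,6,7,8,8a-octahydroazulene-5-carboxylate | O[C@@H]1C[C@H](C)[C@H]2CC(=O)C(C)=C2C[C@@H]1C(=O)OCC | intermediate
23 | ethyl (5S,6R,8S,8aR)-2,6-dihydroxy-3,8-dimethyl-1,2,4,5,6,7,8,8a-octahydroazulene-5-carboxylate (C2 epimers) | O[C@@H]1C[C@H](C)[C@H]2CC(O)C(C)=C2C[C@@H]1C(=O)OCC | intermediate
24 | 1-[(5S,6R,8S,8aR)-2,6-dihydroxy-3,8-dimethyl-1,2,4,5,6,7,8,8a-octahydroazulen-5-yl]ethan-1-one (C2 epimers; present as its magnesium alkoxide) | O[C@@H]1C[C@H](C)[C@H]2CC(O)C(C)=C2C[C@@H]1C(C)=O | intermediate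
25 | (5S,6R,8S,8aR)-5-(2-hydroxypropan-2-yl)-3,8-dimethyl-1,2,4,5,6,7,8,8a-octahydroazulene-2,6-diol (C2 epimers) | O[C@@H]1C[C@H](C)[C@H]2CC(O)C(C)=C2C[C@@H]1C(C)(C)O | intermediate
26 | (5S,6R,8S,8aR)-6-hydroxy-5-(2-hydroxypropan-2-yl)-3,8-dimethyl-4,5,6,7,8,8a-hexahydroazulen-2(1H)-one | O[C@@H]1C[C@H](C)[C@H]2CC(=O)C(C)=C2C[C@@H]1C(C)(C)O | intermediate
27 | (5S,6R,8S,8aR)-5-(2-hydroxypropan-2-yl)-3,8-dimethyl-2-oxo-1,2,4,5,6,7,8,8a-octahydroazulen-6-yl 2-methylprop-2-enoate | C=C(C)C(=O)O[C@@H]1C[C@H](C)[C@H]2CC(=O)C(C)=C2C[C@@H]1C(C)(C)O | intermediate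
28 | (5S,6R,8S,8aR)-5-(2-acetoxypropan-2-yl)-3,8-dimethyl-2-oxo-1,2,4,5,6,7,8,8a-octahydroazulen-6-yl 2-methylprop-2-enoate (guaiane numbering 1R,7S,8R,10S) | C=C(C)C(=O)O[C@@H]1C[C@H](C)[C@H]2CC(=O)C(C)=C2C[C@@H]1C(C)(C)OC(C)=O | target

## Step count and least certain steps

Total step count: 17. Longest linear sequence: 17 steps (from 1 and 2 to 28); 8 and 13 enter as single reagents.

**Step 10 (key step).** The cyclopropane carries a silyloxy donor at C8 and acceptors at C7 and, after O-silylation, at C5. The most likely failure is its heterolytic opening under TBSOTf or the ammonium triflate before the sigmatropic shift. Diels–Alder dimerisation of the silyloxycyclopentadiene is a second risk, because the inward methyl slows the Cope shift.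

Fallback, from 17 back to the route at 21, with no silylating agent: 17 is deconjugated by the classical sequence of extended-enolate formation at C1 (KOt-Bu, t-BuOH/THF, low temperature) and kinetic protonation at C4 with acetic acid. This gives the β,γ-unsaturated ketone ethyl (1R,2S,3S)-2-[(tert-butyldimethylsilyl)oxy]-3-(5-methyl-4-oxocyclopent-1-en-1-yl)-2-[(1Z)-prop-1-en-1-yl]cyclopropane-1-carboxylate F1. F1 already holds the C1=C5 bond with an inward hydrogen. It should rearrange as a neutral cis-dialkenylcyclopropane on gentle warming in toluene to the cycloheptadiene ethyl (5R,8R,8aR)-6-[(tert-butyldimethylsilyl)oxy]-3,8-dimethyl-2-oxo-1,2,3,5,8,8a-hexahydroazulene-5-carboxylate F2. Aqueous HCl as in step 11 then hydrolyses the C8 enol ether and brings the C5=C6 bond into conjugation, which gives 21.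

**Step 5.** The most likely failure is enolisation with the wrong geometry (ring cis to oxygen). The doubly activated C6 methylene is deprotonated through an early transition state, and the enolate may equilibrate. This would give a cyclopropane with the two arms trans.

Fallback, from 10 back to the route at 20, by a stereoconvergent thermal path:
- The (Z)-enol ether tert-butyl(dimethyl){[(1Z)-1-[(3R)-2-methyl-3-(triethylsilyloxy)cyclopent-1-en-1-yl]pent-1-en-3-yn-2-yl]oxy}silane F3 is cyclopropanated as in step 6. With the ester again anti to the ring and the ligand-controlled ester carbon unchanged, this gives the C2 epimer ethyl (1R,2R,3S)-2-[(tert-butyldimethylsilyl)oxy]-3-[(3R)-2-methyl-3-(triethylsilyloxy)cyclopent-1-en-1-yl]-2-(prop-1-yn-1-yl)cyclopropane-1-carboxylate F4.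
- The conditions of steps 7 to 9 lead through the alcohol ethyl (1R,2R,3S)-2-[(tert-butyldimethylsilyl)oxy]-3-[(3R)-3-hydroxy-2-methylcyclopent-1-en-1-yl]-2-(prop-1-yn-1-yl)cyclopropane-1-carboxylate F5 and the enone ethyl (1R,2R,3S)-2-[(tert-butyldimethylsilyl)oxy]-3-(2-methyl-3-oxocyclopent-1-en-1-yl)-2-(prop-1-yn-1-yl)cyclopropane-1-carboxylate F6 to the trans-dialkenylcyclopropane ethyl (1R,2R,3S)-2-[(tert-butyldimethylsilyl)oxy]-3-(2-methyl-3-oxocyclopent-1-en-1-yl)-2-[(1Z)-prop-1-en-1-yl]cyclopropane-1-carboxylate F7.
- F7 is silylated as in step 10 to the dienol ether ethyl (1R,2R,3S)-2-[(tert-butyldimethylsilyl)oxy]-3-{4-[(tert-butyldimethylsilyl)oxy]-5-methylcyclopenta-1,4-dien-1-yl}-2-[(1Z)-prop-1-en-1-yl]cyclopropane-1-carboxylate F8.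
- At higher temperature (xylene, about 140 °C) the doubly allylic, oxygen-substituted C6–C8 bond of F8 should break reversibly. Rotation about C8 and reclosure give 19, which rearranges to 20. Rotation at C6 would give the all-cis isomer, which cannot reach the boat and reverts. Because the ester-bearing carbon is untouched, only 19 is Cope-competent, and the same enantiomer of 20 results.

**Step 6.** The most likely failure is poor facial discrimination by the catalyst on a trisubstituted, doubly conjugated enol ether. Competing attack on the ring alkene or the alkyne and carbenoid dimerisation are also possible.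

Fallback, from 12 back to the route at 14, by internal resolution instead of catalyst control: 12 is cyclopropanated with 13 and Rh2(OAc)4. The two trans-ester cyclopropanes are then diastereomers because of the (R)-carbinol centre. Compound 14 is separated by chromatography from its cyclopropane antipode ethyl (1S,2R,3R)-2-[(tert-butyldimethylsilyl)oxy]-3-[(3R)-2-methyl-3-(triethylsilyloxy)cyclopent-1-en-1-yl]-2-(prop-1-yn-1-yl)cyclopropane-1-carboxylate F9 and continues in step 7.

**Step 12.** The most likely failure is poor facial selectivity at C8 under dynamic conditions. The remote C1/C10 centres may oppose the catalyst, so that the other C7 epimer is reduced from the other face. Slow turnover of the largely enolised β-keto ester is a second risk.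

Fallback, from 21 back to the route at 26, setting C7 by catalyst and C8 by the substrate:
- Hydrogenation of 21 with RuCl2[(S)-BINAP] and H2 in MeOH/CH2Cl2 proceeds through the metal chelate, which is reliably anti-selective for cyclic β-keto esters. It should give the trans hydroxy ester ethyl (5S,6S,8S,8aR)-6-hydroxy-3,8-dimethyl-2-oxo-1,2,4,5,6,7,8,8a-octahydroazulene-5-carboxylate F10 with C7 correct.
- The conditions of step 13 give the diol ester ethyl (5S,6S,8S,8aR)-2,6-dihydroxy-3,8-dimethyl-1,2,4,5,6,7,8,8a-octahydroazulene-5-carboxylate F11.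
- The conditions of step 14 lead through the methyl ketone 1-[(5S,6S,8S,8aR)-2,6-dihydroxy-3,8-dimethyl-1,2,4,5,6,7,8,8a-octahydroazulen-5-yl]ethan-1-one F12 to the triol (5S,6S,8S,8aR)-5-(2-hydroxypropan-2-yl)-3,8-dimethyl-1,2,4,5,6,7,8,8a-octahydroazulene-2,6-diol F13.
- Dess–Martin periodinane oxidises both secondary alcohols to the dione (5R,8S,8aR)-5-(2-hydroxypropan-2-yl)-3,8-dimethyl-4,5,7,8-tetrahydroazulene-2,6(1H,8aH)-dione F14.
- Chelation-controlled Narasaka–Prasad reduction (Et2BOMe, NaBH4, THF/MeOH, −78 °C) should reduce the chelated saturated C8 ketone faster than the hindered enone. Hydride should enter anti to the C7–C6 ring bond, which gives the cis diol 26.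

## Further compounds

F1 | step 10 | ethyl (1R,2S,3S)-2-[(tert-butyldimethylsilyl)oxy]-3-(5-methyl-4-oxocyclopent-1-en-1-yl)-2-[(1Z)-prop-1-en-1-yl]cyclopropane-1-carboxylate (methyl-bearing ring carbon as epimers) | CC1C(=O)CC=C1[C@@H]2[C@@H](C(=O)OCC)[C@]2(O[Si](C)(C)C(C)(C)C)/C=C\C
F2 | step 10 | ethyl (5R,8R,8aR)-6-[(tert-butyldimethylsilyl)oxy]-3,8-dimethyl-2-oxo-1,2,3,5,8,8a-hexahydroazulene-5-carboxylate (C3 epimers) | CC1C(=O)C[C@H]2C1=C[C@@H](C(=O)OCC)C(O[Si](C)(C)C(C)(C)C)=C[C@@H]2C
F3 | step 5 | tert-butyl(dimethyl){[(1Z)-1-[(3R)-2-methyl-3-(triethylsilyloxy)cyclopent-1-en-1-yl]pent-1-en-3-yn-2-yl]oxy}silane | CC#C/C(O[Si](C)(C)C(C)(C)C)=C/C1=C(C)[C@H](O[Si](CC)(CC)CC)CC1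
F4 | step 5 | ethyl (1R,2R,3S)-2-[(tert-butyldimethylsilyl)oxy]-3-[(3R)-2-methyl-3-(triethylsilyloxy)cyclopent-1-en-1-yl]-2-(prop-1-yn-1-yl)cyclopropane-1-carboxylate | CC1=C(CC[C@H]1O[Si](CC)(CC)CC)[C@@H]2[C@@H](C(=O)OCC)[C@@]2(O[Si](C)(C)C(C)(C)C)C#CC
F5 | step 5 | ethyl (1R,2R,3S)-2-[(tert-butyldimethylsilyl)oxy]-3-[(3R)-3-hydroxy-2-methylcyclopent-1-en-1-yl]-2-(prop-1-yn-1-yl)cyclopropane-1-carboxylate | CC1=C(CC[C@H]1O)[C@@H]2[C@@H](C(=O)OCC)[C@@]2(O[Si](C)(C)C(C)(C)C)C#CC
F6 | step 5 | ethyl (1R,2R,3S)-2-[(tert-butyldimethylsilyl)oxy]-3-(2-methyl-3-oxocyclopent-1-en-1-yl)-2-(prop-1-yn-1-yl)cyclopropane-1-carboxylate | CC1=C(CCC1=O)[C@@H]2[C@@H](C(=O)OCC)[C@@]2(O[Si](C)(C)C(C)(C)C)C#CC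
F7 | step 5 | ethyl (1R,2R,3S)-2-[(tert-butyldimethylsilyl)oxy]-3-(2-methyl-3-oxocyclopent-1-en-1-yl)-2-[(1Z)-prop-1-en-1-yl]cyclopropane-1-carboxylate | CC1=C(CCC1=O)[C@@H]2[C@@H](C(=O)OCC)[C@@]2(O[Si](C)(C)C(C)(C)C)/C=C\C
F8 | step 5 | ethyl (1R,2R,3S)-2-[(tert-butyldimethylsilyl)oxy]-3-{4-[(tert-butyldimethylsilyl)oxy]-5-methylcyclopenta-1,4-dien-1-yl}-2-[(1Z)-prop-1-en-1-yl]cyclopropane-1-carboxylate | CC1=C(O[Si](C)(C)C(C)(C)C)CC=C1[C@@H]2[C@@H](C(=O)OCC)[C@@]2(O[Si](C)(C)C(C)(C)C)/C=C\C
F9 | step 6 | ethyl (1S,2R,3R)-2-[(tert-butyldimethylsilyl)oxy]-3-[(3R)-2-methyl-3-(triethylsilyloxy)cyclopent-1-en-1-yl]-2-(prop-1-yn-1-yl)cyclopropane-1-carboxylate | CC1=C(CC[C@H]1O[Si](CC)(CC)CC)[C@H]2[C@H](C(=O)OCC)[C@@]2(O[Si](C)(C)C(C)(C)C)C#CC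
F10 | step 12 | ethyl (5S,6S,8S,8aR)-6-hydroxy-3,8-dimethyl-2-oxo-1,2,4,5,6,7,8,8a-octahydroazulene-5-carboxylate | O[C@H]1C[C@H](C)[C@H]2CC(=O)C(C)=C2C[C@@H]1C(=O)OCC
F11 | step 12 | ethyl (5S,6S,8S,8aR)-2,6-dihydroxy-3,8-dimethyl-1,2,4,5,6,7,8,8a-octahydroazulene-5-carboxylate (C2 epimers) | O[C@H]1C[C@H](C)[C@H]2CC(O)C(C)=C2C[C@@H]1C(=O)OCC
F12 | step 12 | 1-[(5S,6S,8S,8aR)-2,6-dihydroxy-3,8-dimethyl-1,2,4,5,6,7,8,8a-octahydroazulen-5-yl]ethan-1-one (C2 epimers) | O[C@H]1C[C@H](C)[C@H]2CC(O)C(C)=C2C[C@@H]1C(C)=O
F13 | step 12 | (5S,6S,8S,8aR)-5-(2-hydroxypropan-2-yl)-3,8-dimethyl-1,2,4,5,6,7,8,8a-octahydroazulene-2,6-diol (C2 epimers) | O[C@H]1C[C@H](C)[C@H]2CC(O)C(C)=C2C[C@@H]1C(C)(C)O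
F14 | step 12 | (5R,8S,8aR)-5-(2-hydroxypropan-2-yl)-3,8-dimethyl-4,5,7,8-tetrahydroazulene-2,6(1H,8aH)-dione | O=C1C[C@H](C)[C@H]2CC(=O)C(C)=C2C[C@@H]1C(C)(C)O
A1 | alternative 1 | (10R)-8,8-ethylenedioxy-11,12,13-trinoreudesma-1,4-dien-3-one (4,10-dimethyl decalin dienone, eudesmane numbering) | CC1=C2CCC3(OCCO3)C[C@]2(C)C=CC1=O
A2 | alternative 1 | 10-acetoxy-8,8-ethylenedioxy-11,12,13-trinorguai-4-en-3-one | CC1=C2CCC3(OCCO3)C[C@](C)(OC(C)=O)[C@H]2CC1=O
A3 | alternative 2 | cyclohept-1-ene with the C7, C8 and C10 substituents of the target and a (4S)-1-pivaloyloxyprop-2-yn-1-yl group on C5 (guaiane numbering) | C=C(C)C(=O)O[C@@H]1C[C@H](C)C=C(C[C@@H]1C(C)(C)OC(C)=O)[C@@H](OC(=O)C(C)(C)C)C#C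
A4 | alternative 2 | 4-desmethyl analogue of the target enone | C=C(C)C(=O)O[C@@H]1C[C@H](C)[C@H]2CC(=O)C=C2C[C@@H]1C(C)(C)OC(C)=O
A5 | alternative 3 | methyl 5-[(1R)-1-(2-{2-acetoxy-3-[(trimethylsilyl)methyl]but-3-en-1-yl}-1,3-dioxolan-2-yl)ethyl]furan-3-carboxylate (acetate carbon as epimers) | COC(=O)c1coc(c1)[C@@H](C)C2(OCCO2)CC(OC(C)=O)C(=C)C[Si](C)(C)C
A6 | alternative 3 | oxygen-bridged (C5–O–C8) tricyclic enoate with C10 methylene and C3 ethylene ketal | COC(=O)C1=C[C@@]23O[C@@H]1CC(=C)[C@H]2CC4(OCCO4)[C@@H]3C
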